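**Retrosynthetic overview**
- Target ⇒ its but‑2‑ynoate ester, because a late syn‑hydroalumination/formaldehyde trapping builds the (Z)‑2‑(hydroxymethyl)but‑2‑enoate without a protected acid; the ynoate ester ⇒ (1S,2R)‑1,3‑diol + but‑2‑ynoic acid.
- Diol ⇒ its primary TBS ether ⇒ disconnection of the bond between the carbinol carbon and the carbon bearing CH2O: veratraldehyde + (2E,4E)‑5‑(3,4‑dimethoxyphenyl)penta‑2,4‑dienyl TBS ether, joined by a Ni‑catalysed enantioselective reductive diene–aldehyde coupling that sets both stereocentres.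
- Enabling feature: the bis‑homoallylic alcohol array O–C1(aryl)–C2–CH2–CH=CH–aryl (a 1‑aryl‑pent‑4‑en‑1‑ol) with 1,2‑anti OH/CH2O; the veratryl ring on the alkene conjugates the diene and the derived allylnickel and so fixes where the C–C and C–H bonds form.
- Dienyl ether ⇒ veratraldehyde + triethyl 4‑phosphonocrotonate (vinylogous HWE, DIBAL‑H, TBSCl); both C6–C3 halves come from veratraldehyde.
- No ring is formed at any stage; the two veratryl rings are carried through from veratraldehyde.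

Key step: step 4

Assumption (chemistry): the (R)‑configured spirobiindane phosphoramidite is taken to be the ligand antipode that leads to the (1S,2R) series in step 4; if the sense of induction is the opposite, its enantiomer is used and nothing else changes.

Step 1
Reactants: 1 veratraldehyde (3,4‑dimethoxybenzaldehyde); 2 triethyl 4‑phosphonocrotonate [ethyl (2E)‑4‑(diethoxyphosphoryl)but‑2‑enoate]
Product: 3 ethyl (2E,4E)‑5‑(3,4‑dimethoxyphenyl)penta‑2,4‑dienoate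
Conditions: LiOH·H2O, 4 Å MS, THF, reflux
Reagents that add atoms: none
Why: Vinylogous Horner–Wadsworth–Emmons olefination, in which the γ‑phosphonate anion adds to the aldehyde and loses phosphate to give the new aryl‑conjugated double bond as the E isomer, the E double bond of the reagent being kept.

Step 2
Reactants: 3 ethyl (2E,4E)‑5‑(3,4‑dimethoxyphenyl)penta‑2,4‑dienoate
Product: 4 (2E,4E)‑5‑(3,4‑dimethoxyphenyl)penta‑2,4‑dien‑1‑ol
Conditions: DIBAL‑H (2.2 equiv), CH2Cl2, −78 °C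
Reagents that add atoms: none
Why: 1,2‑Reduction of a conjugated ester by DIBAL‑H should give the allylic alcohol and leave the diene untouched.

Step 3
Reactants: 4 (2E,4E)‑5‑(3,4‑dimethoxyphenyl)penta‑2,4‑dien‑1‑ol
Product: 5 tert‑butyl{[(2E,4E)‑5‑(3,4‑dimethoxyphenyl)penta‑2,4‑dien‑1‑yl]oxy}dimethylsilane
Conditions: TBSCl, imidazole, CH2Cl2, 0 °C → rt
Reagents that add atoms: tert‑butyldimethylsilyl chloride (TBSCl), CC(C)(C)[Si](C)(C)Cl
Why: Imidazole‑promoted silylation of a primary allylic alcohol; the silyl ether, unlike an ester or a free alcohol, should not be ionised by Ni(0)/Zn in the next step.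

Step 4
Reactants: 5 tert‑butyl{[(2E,4E)‑5‑(3,4‑dimethoxyphenyl)penta‑2,4‑dien‑1‑yl]oxy}dimethylsilane; 1 veratraldehyde
Product: 6 (1S,2R,4E)‑2‑{[(tert‑butyldimethylsilyl)oxy]methyl}‑1,5‑bis(3,4‑dimethoxyphenyl)pent‑4‑en‑1‑ol
Conditions: Ni(acac)2 (5 mol%), (R)‑spirobiindane phosphoramidite (SIPHOS type, 6 mol%), Et2Zn (2.5 equiv), toluene, 0 °C → rt
Reagents that add atoms: none
Why: Proposed new method: Ni(0) (from Ni(acac)2 and Et2Zn) bound to the chiral phosphoramidite should take up diene 5 as its s‑cis η4 complex together with aldehyde 1 and join them by oxidative cyclisation, making the bond between the aldehyde carbon (C1 of 6) and diene carbon C2 and leaving an η3‑allylnickel alkoxide over C3–C5; ethyl transfer from zinc to nickel, β‑hydride elimination (loss of ethylene) and C–H reductive elimination at C3 then complete a net hydro‑hydroxyalkylation of the C2=C3 bond. The closest known reaction type is the nickel/spiro‑phosphoramidite‑catalysed reductive coupling of (E,E)‑1,4‑diaryl‑1,3‑dienes with aromatic aldehydes and Et2Zn, which gives anti bis‑homoallylic alcohols; new here is an unsymmetrical 1‑aryl‑4‑(silyloxymethyl) diene. No ring of the product is closed, the five‑membered oxanickelacycle (Ni, O, C1, C2, C3; formed by oxidative cyclisation) being only a transient intermediate. C2 is set relative to C1 by the (2E) geometry of 5, which keeps CH2OTBS in the outer position of the diene complex and trans to the aryl group of the aldehyde on the nickelacycle (1,2‑anti), and the absolute configuration at C1 (S) is set by the ligand, which decides the face of the aldehyde that is attacked. The step needs C–C bond formation at C2 and not at C5, hydrogen delivery to C3 and not to C5, anti diastereoselectivity and enantioselectivity: the veratryl ring on C5 should secure the first two (only bonding at C2 gives an aryl‑conjugated allylnickel, and only hydrogen at C3 restores the styrene), the E,E geometry the third and the ligand the fourth.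

Step 5
Reactants: 6 (1S,2R,4E)‑2‑{[(tert‑butyldimethylsilyl)oxy]methyl}‑1,5‑bis(3,4‑dimethoxyphenyl)pent‑4‑en‑1‑ol
Product: 7 (1S,2R)‑1‑(3,4‑dimethoxyphenyl)‑2‑[(2E)‑3‑(3,4‑dimethoxyphenyl)prop‑2‑en‑1‑yl]propane‑1,3‑diol
Conditions: TBAF, THF, 0 °C → rt
Reagents that add atoms: none
Why: Fluoride cleaves the Si–O bond (strong Si–F bond) and frees the primary alcohol without touching either stereocentre.

Step 6
Reactants: 7 (1S,2R)‑1‑(3,4‑dimethoxyphenyl)‑2‑[(2E)‑3‑(3,4‑dimethoxyphenyl)prop‑2‑en‑1‑yl]propane‑1,3‑diol; 8 but‑2‑ynoic acid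
Product: 9 (2R,3S)‑3‑(3,4‑dimethoxyphenyl)‑2‑[(2E)‑3‑(3,4‑dimethoxyphenyl)prop‑2‑en‑1‑yl]‑3‑hydroxypropyl but‑2‑ynoate
Conditions: DCC (1.05 equiv), DMAP (0.1 equiv), CH2Cl2, −20 → 0 °C
Reagents that add atoms: none
Why: Steglich esterification, in which the activated acyl group should go to the unhindered primary hydroxyl much faster than to the secondary benzylic hydroxyl next to the branched carbon; an ynoate has no olefin geometry to lose.

Step 7
Reactants: 9 (2R,3S)‑3‑(3,4‑dimethoxyphenyl)‑2‑[(2E)‑3‑(3,4‑dimethoxyphenyl)prop‑2‑en‑1‑yl]‑3‑hydroxypropyl but‑2‑ynoate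
Product: 11 (2R,3S)‑3‑(3,4‑dimethoxyphenyl)‑2‑[(2E)‑3‑(3,4‑dimethoxyphenyl)prop‑2‑en‑1‑yl]‑3‑hydroxypropyl (2Z)‑2‑(hydroxymethyl)but‑2‑enoate, via vinylalane 10 (not isolated)
Conditions: DIBAL‑H (2.3 equiv), NMO (2.3 equiv), THF, 0 °C; then HCHO (g, from paraformaldehyde), −20 → 0 °C
Reagents that add atoms: formaldehyde, C=O
Why: Syn‑hydroalumination of the ynoate by the DIBAL‑H·NMO complex (hydride to C3, aluminium to C2) followed by addition of the α‑alumino acrylate to formaldehyde (vinylalumination, a reductive aldol) should place CH3 cis to the ester and so give the Z olefin, the free benzylic hydroxyl being masked in the flask as its aluminium alkoxide.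

**Compound list**
1 | veratraldehyde (3,4‑dimethoxybenzaldehyde) | COc1ccc(C=O)cc1OC | starting material
2 | triethyl 4‑phosphonocrotonate [ethyl (2E)‑4‑(diethoxyphosphoryl)but‑2‑enoate] | CCOC(=O)/C=C/CP(=O)(OCC)OCC | starting material
3 | ethyl (2E,4E)‑5‑(3,4‑dimethoxyphenyl)penta‑2,4‑dienoate | CCOC(=O)/C=C/C=C/c1ccc(OC)c(OC)c1 | intermediate
4 | (2E,4E)‑5‑(3,4‑dimethoxyphenyl)penta‑2,4‑dien‑1‑ol | OC/C=C/C=C/c1ccc(OC)c(OC)c1 | intermediate
5 | tert‑butyl{[(2E,4E)‑5‑(3,4‑dimethoxyphenyl)penta‑2,4‑dien‑1‑yl]oxy}dimethylsilane | CC(C)(C)[Si](C)(C)OC/C=C/C=C/c1ccc(OC)c(OC)c1 | intermediate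
6 | (1S,2R,4E)‑2‑{[(tert‑butyldimethylsilyl)oxy]methyl}‑1,5‑bis(3,4‑dimethoxyphenyl)pent‑4‑en‑1‑ol | CC(C)(C)[Si](C)(C)OC[C@@H](C/C=C/c1ccc(OC)c(OC)c1)[C@H](O)c1ccc(OC)c(OC)c1 | intermediate
7 | (1S,2R)‑1‑(3,4‑dimethoxyphenyl)‑2‑[(2E)‑3‑(3,4‑dimethoxyphenyl)prop‑2‑en‑1‑yl]propane‑1,3‑diol | OC[C@@H](C/C=C/c1ccc(OC)c(OC)c1)[C@H](O)c1ccc(OC)c(OC)c1 | intermediate
8 | but‑2‑ynoic acid | CC#CC(=O)O | starting material
9 | (2R,3S)‑3‑(3,4‑dimethoxyphenyl)‑2‑[(2E)‑3‑(3,4‑dimethoxyphenyl)prop‑2‑en‑1‑yl]‑3‑hydroxypropyl but‑2‑ynoate | CC#CC(=O)OC[C@@H](C/C=C/c1ccc(OC)c(OC)c1)[C@H](O)c1ccc(OC)c(OC)c1 | intermediate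
10 | (2R,3S)‑3‑[(diisobutylalumanyl)oxy]‑3‑(3,4‑dimethoxyphenyl)‑2‑[(2E)‑3‑(3,4‑dimethoxyphenyl)prop‑2‑en‑1‑yl]propyl (2E)‑2‑(diisobutylalumanyl)but‑2‑enoate (vinylalane) | C/C=C(/[Al](CC(C)C)CC(C)C)C(=O)OC[C@@H](C/C=C/c1ccc(OC)c(OC)c1)[C@H](O[Al](CC(C)C)CC(C)C)c1ccc(OC)c(OC)c1 | intermediate
11 | (2R,3S)‑3‑(3,4‑dimethoxyphenyl)‑2‑[(2E)‑3‑(3,4‑dimethoxyphenyl)prop‑2‑en‑1‑yl]‑3‑hydroxypropyl (2Z)‑2‑(hydroxymethyl)but‑2‑enoate | C/C=C(/CO)C(=O)OC[C@@H](C/C=C/c1ccc(OC)c(OC)c1)[C@H](O)c1ccc(OC)c(OC)c1 | target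

**Step count**
Total step count: 7. Longest linear sequence: 7 steps (1 → 3 → 4 → 5 → 6 → 7 → 9 → 11).

**Steps most likely to fail**

Step 4 (proposed new method). What may go wrong: bond formation at the aryl‑bearing diene terminus, hydrogen delivery to the benzylic end of the allylnickel (giving the non‑conjugated homoallylic isomer), incomplete facial control by the ligand on this unsymmetrical diene, or competing ethyl transfer from zinc to the aldehyde. The fallback uses known chemistry, sets out from 1 and rejoins the route at 7. (S)‑4‑Benzyloxazolidin‑2‑one is N‑acylated with pent‑4‑enoyl chloride (Et3N, DMAP cat., CH2Cl2) to give (4S)‑4‑benzyl‑3‑(pent‑4‑enoyl)‑1,3‑oxazolidin‑2‑one F1. Cross‑metathesis with 3,4‑dimethoxystyrene (second‑generation Ru benzylidene catalyst, CH2Cl2, 40 °C) should give (4S)‑4‑benzyl‑3‑[(4E)‑5‑(3,4‑dimethoxyphenyl)pent‑4‑enoyl]‑1,3‑oxazolidin‑2‑one F2. Bu2BOTf/iPr2NEt (CH2Cl2, 0 °C) converts it into (4S)‑4‑benzyl‑3‑[(1Z,4E)‑1‑[(dibutylboranyl)oxy]‑5‑(3,4‑dimethoxyphenyl)penta‑1,4‑dien‑1‑yl]‑1,3‑oxazolidin‑2‑one F3. This enolate adds to 1 at −78 → 0 °C (Evans syn‑aldol, chair Zimmerman–Traxler transition state, face set by the benzyl group) and should give (4S)‑4‑benzyl‑3‑[(2S,3S)‑3‑(3,4‑dimethoxyphenyl)‑2‑[(2E)‑3‑(3,4‑dimethoxyphenyl)prop‑2‑en‑1‑yl]‑3‑hydroxypropanoyl]‑1,3‑oxazolidin‑2‑one F4. LiBH4/MeOH (THF, 0 °C) then removes the auxiliary reductively and gives 7.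

Step 7. What may go wrong: 1,2‑reduction of the ester instead of conjugate hydroalumination, loss of olefin geometry in the α‑alumino acrylate before it is trapped, or acyl transfer to the neighbouring aluminium alkoxide. The fallback sets out from 9 and comes back at 11, replacing the aluminium reductive aldol by a palladium sequence under neutral conditions. Pd(PPh3)4‑catalysed syn‑hydrostannation with Bu3SnH (THF, rt) should give (2R,3S)‑3‑(3,4‑dimethoxyphenyl)‑2‑[(2E)‑3‑(3,4‑dimethoxyphenyl)prop‑2‑en‑1‑yl]‑3‑hydroxypropyl (2E)‑2‑(tributylstannyl)but‑2‑enoate F5. Iododestannylation with I2 (1.0 equiv, CH2Cl2, −78 °C) gives, with retention, (2R,3S)‑3‑(3,4‑dimethoxyphenyl)‑2‑[(2E)‑3‑(3,4‑dimethoxyphenyl)prop‑2‑en‑1‑yl]‑3‑hydroxypropyl (2E)‑2‑iodobut‑2‑enoate F6. Stille coupling with (tributylstannyl)methanol (Pd(PPh3)4, dioxane, 80 °C) replaces iodine by CH2OH with retention and gives 11.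

Step 6. What may go wrong: insufficient site selectivity of acyl transfer (esterification of the secondary benzylic hydroxyl or of both hydroxyls) and conjugate addition of DMAP to the activated ynoate. The fallback sets out from 6 and comes back at 9, telling the two hydroxyls apart by protection instead of by rate. TBSOTf/2,6‑lutidine (CH2Cl2, −78 °C) gives (1S,2R,4E)‑1‑[(tert‑butyldimethylsilyl)oxy]‑2‑{[(tert‑butyldimethylsilyl)oxy]methyl}‑1,5‑bis(3,4‑dimethoxyphenyl)pent‑4‑ene F7. HF·pyridine buffered with pyridine (THF, 0 °C) should cleave only the primary silyl ether and give (2R,3S)‑3‑[(tert‑butyldimethylsilyl)oxy]‑3‑(3,4‑dimethoxyphenyl)‑2‑[(2E)‑3‑(3,4‑dimethoxyphenyl)prop‑2‑en‑1‑yl]propan‑1‑ol F8. Esterification with 8 (DCC, DMAP cat., CH2Cl2, 0 °C) gives (2R,3S)‑3‑[(tert‑butyldimethylsilyl)oxy]‑3‑(3,4‑dimethoxyphenyl)‑2‑[(2E)‑3‑(3,4‑dimethoxyphenyl)prop‑2‑en‑1‑yl]propyl but‑2‑ynoate F9. HF·pyridine (THF, rt) then frees the secondary hydroxyl and gives 9.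

**Further compounds**
F1 | step 4 | (4S)‑4‑benzyl‑3‑(pent‑4‑enoyl)‑1,3‑oxazolidin‑2‑one | C=CCCC(=O)N1[C@@H](Cc2ccccc2)COC1=O
F2 | step 4 | (4S)‑4‑benzyl‑3‑[(4E)‑5‑(3,4‑dimethoxyphenyl)pent‑4‑enoyl]‑1,3‑oxazolidin‑2‑one | COc1ccc(/C=C/CCC(=O)N2[C@@H](Cc3ccccc3)COC2=O)cc1OC
F3 | step 4 | (4S)‑4‑benzyl‑3‑[(1Z,4E)‑1‑[(dibutylboranyl)oxy]‑5‑(3,4‑dimethoxyphenyl)penta‑1,4‑dien‑1‑yl]‑1,3‑oxazolidin‑2‑one | CCCCB(CCCC)O/C(=C\C/C=C/c1ccc(OC)c(OC)c1)N1[C@@H](Cc2ccccc2)COC1=O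
F4 | step 4 | (4S)‑4‑benzyl‑3‑[(2S,3S)‑3‑(3,4‑dimethoxyphenyl)‑2‑[(2E)‑3‑(3,4‑dimethoxyphenyl)prop‑2‑en‑1‑yl]‑3‑hydroxypropanoyl]‑1,3‑oxazolidin‑2‑one | O=C(N1[C@@H](Cc2ccccc2)COC1=O)[C@@H](C/C=C/c1ccc(OC)c(OC)c1)[C@H](O)c1ccc(OC)c(OC)c1
F5 | step 7 | (2R,3S)‑3‑(3,4‑dimethoxyphenyl)‑2‑[(2E)‑3‑(3,4‑dimethoxyphenyl)prop‑2‑en‑1‑yl]‑3‑hydroxypropyl (2E)‑2‑(tributylstannyl)but‑2‑enoate | C/C=C(/[Sn](CCCC)(CCCC)CCCC)C(=O)OC[C@@H](C/C=C/c1ccc(OC)c(OC)c1)[C@H](O)c1ccc(OC)c(OC)c1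
F6 | step 7 | (2R,3S)‑3‑(3,4‑dimethoxyphenyl)‑2‑[(2E)‑3‑(3,4‑dimethoxyphenyl)prop‑2‑en‑1‑yl]‑3‑hydroxypropyl (2E)‑2‑iodobut‑2‑enoate | C/C=C(/I)C(=O)OC[C@@H](C/C=C/c1ccc(OC)c(OC)c1)[C@H](O)c1ccc(OC)c(OC)c1
F7 | step 6 | (1S,2R,4E)‑1‑[(tert‑butyldimethylsilyl)oxy]‑2‑{[(tert‑butyldimethylsilyl)oxy]methyl}‑1,5‑bis(3,4‑dimethoxyphenyl)pent‑4‑ene | CC(C)(C)[Si](C)(C)OC[C@@H](C/C=C/c1ccc(OC)c(OC)c1)[C@H](O[Si](C)(C)C(C)(C)C)c1ccc(OC)c(OC)c1
F8 | step 6 | (2R,3S)‑3‑[(tert‑butyldimethylsilyl)oxy]‑3‑(3,4‑dimethoxyphenyl)‑2‑[(2E)‑3‑(3,4‑dimethoxyphenyl)prop‑2‑en‑1‑yl]propan‑1‑ol | OC[C@@H](C/C=C/c1ccc(OC)c(OC)c1)[C@H](O[Si](C)(C)C(C)(C)C)c1ccc(OC)c(OC)c1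
F9 | step 6 | (2R,3S)‑3‑[(tert‑butyldimethylsilyl)oxy]‑3‑(3,4‑dimethoxyphenyl)‑2‑[(2E)‑3‑(3,4‑dimethoxyphenyl)prop‑2‑en‑1‑yl]propyl but‑2‑ynoate | CC#CC(=O)OC[C@@H](C/C=C/c1ccc(OC)c(OC)c1)[C@H](O[Si](C)(C)C(C)(C)C)c1ccc(OC)c(OC)c1
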